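**Retrosynthetic overview**

- The strategy rests on one feature: each 3-methoxy-4,5-dihydroxyphenyl ring is joined through its aryl C1–C7 (C1'–C7') bond to a primary benzylic CH2, and these two CH2 groups flank the C2-symmetric C8–C8' dimethyl dyad. The two aryl–CH2 bonds are therefore symmetry-equivalent and lie beta to the stereocentres.
- Both aryl–CH2 bonds are cut at once, giving (2S,3S)-1,4-diiodo-2,3-dimethylbutane (used as its 1,4-dizinc reagent) and two molecules of 1,2-bis(benzyloxy)-5-bromo-3-methoxybenzene; a double Negishi coupling joins them and global debenzylation finishes the route.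
- The diiodide comes from oxidative homocoupling of two molecules of the enolate of (R)-4-benzyl-3-propionyloxazolidin-2-one, which sets both stereocentres, followed by reductive auxiliary removal, mesylation and Finkelstein exchange.
- The aryl bromide comes from 5-bromo-o-vanillin by Dakin oxidation and dibenzylation.
- No ring is formed at any stage; both arene rings are bought intact and the chain stays open.

Key step: step 7

Remark on the chemistry: lignan numbering is assumed (C7/C7' benzylic CH2, C8/C8' methine, C9/C9' methyl). The (2S,3S) descriptors of the C4 building blocks and the (8R,8'R) descriptors of the target describe the same spatial arrangement; only the CIP priorities change (CH2O, CH2I and CH2Zn outrank the neighbouring methine, CH2Ar does not).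

**Route**

Step 1
Reactants: 1 (R)-4-benzyl-3-propionyloxazolidin-2-one (2 equiv)
Product: 3 (2S,3S)-1,4-bis[(4R)-4-benzyl-2-oxooxazolidin-3-yl]-2,3-dimethylbutane-1,4-dione, via lithium Z-enolate 2 (not isolated)
Conditions: LiN(i-Pr)2 (1.1 equiv per mole of 1), THF, −78 °C; then anhydrous CuCl2 (1.2 equiv per mole of 1, in DMF), −78 → 0 °C; cold aqueous NH4Cl quench
Reagents that add atoms: none
Why: Oxidative enolate homocoupling with divalent copper as one-electron oxidant joins the alpha-carbons of two molecules of the chelated lithium Z-enolate 2, each reacting on the face opposite the C4 benzyl group of the (R)-auxiliary (the facial sense of an Evans alkylation), which makes both new centres S; the minor dimers are diastereomers and should be removable by chromatography or crystallisation.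

Step 2
Reactants: 3 (2S,3S)-1,4-bis[(4R)-4-benzyl-2-oxooxazolidin-3-yl]-2,3-dimethylbutane-1,4-dione
Product: 4 (2S,3S)-2,3-dimethylbutane-1,4-diol
Conditions: LiBH4 (4 equiv), H2O (4 equiv), THF, 0 °C → rt; minimal aqueous work-up, exhaustive EtOAc extraction
Reagents that add atoms: none
Why: Reductive cleavage of N-acyl oxazolidinones by LiBH4 occurs at the exocyclic carbonyl under non-enolising conditions, so both alpha-stereocentres pass into the diol unchanged and the auxiliary is released intact (a gamma-lactone formed by alkoxide attack on the second imide would be reduced to the same diol).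

Step 3
Reactants: 4 (2S,3S)-2,3-dimethylbutane-1,4-diol
Product: 5 (2S,3S)-2,3-dimethylbutane-1,4-diyl dimethanesulfonate
Conditions: MsCl (2.4 equiv), Et3N (3 equiv), CH2Cl2, 0 °C
Reagents that add atoms: methanesulfonyl chloride CS(=O)(=O)Cl
Why: Sulfonylation of two unhindered primary alcohols by way of sulfene is fast at 0 °C and outruns cyclisation to the tetrahydrofuran, which a direct Appel iodination of this 1,4-diol would risk.

Step 4
Reactants: 5 (2S,3S)-2,3-dimethylbutane-1,4-diyl dimethanesulfonate
Product: 6 (2S,3S)-1,4-diiodo-2,3-dimethylbutane
Conditions: NaI (5 equiv), acetone, reflux, dark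
Reagents that add atoms: sodium iodide [Na+].[I-]
Why: Finkelstein SN2 displacement at two primary carbons is driven by precipitation of sodium methanesulfonate from acetone; the stereocentres are beta to the reacting carbons and take no part.

Step 5
Reactants: 7 5-bromo-2-hydroxy-3-methoxybenzaldehyde
Product: 9 5-bromo-3-methoxybenzene-1,2-diol, via aryl formate 8 (not isolated)
Conditions: NaOH (1.1 equiv), 30% H2O2 (1.2 equiv), THF–H2O, 0 °C → rt, N2; then 1 M HCl
Reagents that add atoms: hydrogen peroxide OO
Why: Dakin oxidation: hydroperoxide adds to the aldehyde ortho to the phenoxide, the electron-rich aryl group migrates to oxygen to give formate 8, and this is hydrolysed in the flask to the catechol; the aryl bromide is inert.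

Step 6
Reactants: 9 5-bromo-3-methoxybenzene-1,2-diol; 10 benzyl bromide (2.4 equiv)
Product: 11 1,2-bis(benzyloxy)-5-bromo-3-methoxybenzene
Conditions: K2CO3 (3 equiv), DMF, 60 °C, N2
Reagents that add atoms: none
Why: Williamson etherification of both phenoxides with benzyl bromide; benzyl ethers are inert to organozinc reagents and palladium cross-coupling, and all four are removed together at the end.

Step 7
Reactants: 6 (2S,3S)-1,4-diiodo-2,3-dimethylbutane; 11 1,2-bis(benzyloxy)-5-bromo-3-methoxybenzene (2.3 equiv)
Product: 13 tetra-O-benzyl sauriol A, via bis(iodozinc) reagent 12 (not isolated)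
Conditions: Zn dust (activated with catalytic BrCH2CH2Br and Me3SiCl), LiCl, THF, 40 °C; supernatant then added to 11, Pd(OAc)2 (4 mol%), SPhos (8 mol%), THF, 25 → 50 °C
Reagents that add atoms: none
Why: Zinc inserts oxidatively into both primary C–I bonds to give dizinc reagent 12; zerovalent palladium ligated by SPhos adds to the C–Br bond of 11, the primary alkyl group is transferred from zinc to palladium, and reductive elimination forms the aryl C1–C7 bond, the same cycle then repeating at C7'. The closest known reaction type is the Negishi coupling of primary alkylzinc halides with aryl bromides, used here twice on one 1,4-dizinc reagent. No ring is closed and no stereocentre is created; C8 and C8' are beta to the metal, carry no acidifying group and are never a reacting centre, so the dyad set in step 1 is carried through. The step needs reductive elimination to outrun beta-hydride elimination at the C8–H bond and needs both termini to couple; the first is secured by a primary alkylpalladium bearing a bulky electron-rich biarylphosphine, the second by an excess of 11 and a titrated, moisture-free zinc reagent.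

Step 8
Reactants: 13 tetra-O-benzyl sauriol A
Product: 14 Sauriol A
Conditions: H2 (1 atm), 10% Pd/C, EtOAc–MeOH, rt; work-up under N2
Reagents that add atoms: none
Why: Hydrogenolysis of the four benzyl aryl ethers over palladium on carbon; the benzylic C–C bonds, the methyl ethers and the stereocentres are untouched.

**Compound list**

1 | (R)-4-benzyl-3-propionyloxazolidin-2-one | CCC(=O)N1[C@H](Cc2ccccc2)COC1=O | starting material
2 | lithium Z-enolate of 1 | C/C=C(\O[Li])N1[C@H](Cc2ccccc2)COC1=O | intermediate (not isolated)
3 | (2S,3S)-1,4-bis[(4R)-4-benzyl-2-oxooxazolidin-3-yl]-2,3-dimethylbutane-1,4-dione | O=C([C@@H](C)[C@H](C)C(=O)N1[C@H](Cc2ccccc2)COC1=O)N1[C@H](Cc2ccccc2)COC1=O | intermediate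
4 | (2S,3S)-2,3-dimethylbutane-1,4-diol | OC[C@@H](C)[C@H](C)CO | intermediate
5 | (2S,3S)-2,3-dimethylbutane-1,4-diyl dimethanesulfonate | CS(=O)(=O)OC[C@@H](C)[C@H](C)COS(C)(=O)=O | intermediate
6 | (2S,3S)-1,4-diiodo-2,3-dimethylbutane | IC[C@@H](C)[C@H](C)CI | intermediate
7 | 5-bromo-2-hydroxy-3-methoxybenzaldehyde | COc1cc(Br)cc(C=O)c1O | starting material
8 | 5-bromo-2-hydroxy-3-methoxyphenyl formate | COc1cc(Br)cc(OC=O)c1O | intermediate (not isolated)
9 | 5-bromo-3-methoxybenzene-1,2-diol | COc1cc(Br)cc(O)c1O | intermediate
10 | benzyl bromide | BrCc1ccccc1 | starting material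
11 | 1,2-bis(benzyloxy)-5-bromo-3-methoxybenzene | COc1cc(Br)cc(OCc2ccccc2)c1OCc1ccccc1 | intermediate
12 | [(2S,3S)-2,3-dimethylbutane-1,4-diyl]bis(iodozinc) | I[Zn]C[C@@H](C)[C@H](C)C[Zn]I | intermediate (not isolated)
13 | tetra-O-benzyl sauriol A, (8R,8'R)-1,4-bis[3,4-bis(benzyloxy)-5-methoxyphenyl]-2,3-dimethylbutane | COc1cc(C[C@@H](C)[C@H](C)Cc2cc(OC)c(OCc3ccccc3)c(OCc3ccccc3)c2)cc(OCc2ccccc2)c1OCc1ccccc1 | intermediate
14 | Sauriol A | COc1cc(C[C@@H](C)[C@H](C)Cc2cc(O)c(O)c(OC)c2)cc(O)c1O | target

**Step count**

Total steps: 8. Longest linear sequence: 6 steps (steps 1, 2, 3, 4, 7, 8); the aryl arm (steps 5, 6) joins at step 7.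

**Steps most likely to fail**

1. Step 7. Zinc insertion at the beta-branched primary iodides may stall, moisture may protonate one C–Zn bond so that only one terminus is arylated, and slow oxidative addition of the electron-rich bromide may let beta-hydride elimination or aryl homocoupling compete. The fallback sets out from 6 and 11 and comes back at 13 by reversing the polarity of the same two bonds. Bromide 11 is converted with Mg turnings and LiCl in THF into [3,4-bis(benzyloxy)-5-methoxyphenyl]magnesium bromide F1. F1 is added slowly to diiodide 6 in THF at 0 °C with catalytic FeCl3 and TMEDA (iron-catalysed Kumada-type aryl–alkyl coupling of primary alkyl halides). The alkyl radical involved is primary and one carbon away from the stereocentre, so the dyad is again untouched.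

2. Step 1. Facial discrimination in the C–C bond formation may be poor, so that the three diastereomeric dimers form in comparable amounts; simple re-protonation or alpha-chlorination of the enolate may also compete. The fallback sets out from 1 (through enolate 2) and comes back at 4, building the dyad one centre at a time. Ethyl (S)-lactate is converted (Tf2O, 2,6-lutidine, CH2Cl2, −78 °C) into ethyl (S)-2-(trifluoromethylsulfonyloxy)propanoate F2. Enolate 2 displaces the triflate with inversion (alkylation of an oxazolidinone enolate with an alpha-triflyloxy ester) to give ethyl (2S,3S)-4-[(R)-4-benzyl-2-oxooxazolidin-3-yl]-2,3-dimethyl-4-oxobutanoate F3. C2 (the ester alpha-carbon) is fixed by the lactate and C3 (the imide alpha-carbon) by the auxiliary. LiBH4 in THF then reduces imide and ester together to diol 4.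

3. Step 5. The electron-rich catechol may be over-oxidised (quinone formation, ring cleavage) in alkaline peroxide or on exposure to air. The fallback sets out from 7 and comes back at 11, so that no free catechol ever meets an oxidant. The phenol of 7 is benzylated first (BnBr, K2CO3, DMF) to 2-(benzyloxy)-5-bromo-3-methoxybenzaldehyde F4. Baeyer–Villiger oxidation (mCPBA, CH2Cl2) gives 2-(benzyloxy)-5-bromo-3-methoxyphenyl formate F5. Methanolysis (K2CO3, MeOH) gives 2-(benzyloxy)-5-bromo-3-methoxyphenol F6, and a second benzylation (BnBr, K2CO3, DMF) gives 11.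

**Further compounds**

F1 | step 7 | [3,4-bis(benzyloxy)-5-methoxyphenyl]magnesium bromide | COc1cc([Mg]Br)cc(OCc2ccccc2)c1OCc1ccccc1
F2 | step 1 | ethyl (S)-2-(trifluoromethylsulfonyloxy)propanoate | CCOC(=O)[C@H](C)OS(=O)(=O)C(F)(F)F
F3 | step 1 | ethyl (2S,3S)-4-[(R)-4-benzyl-2-oxooxazolidin-3-yl]-2,3-dimethyl-4-oxobutanoate | CCOC(=O)[C@@H](C)[C@H](C)C(=O)N1[C@H](Cc2ccccc2)COC1=O
F4 | step 5 | 2-(benzyloxy)-5-bromo-3-methoxybenzaldehyde | COc1cc(Br)cc(C=O)c1OCc1ccccc1
F5 | step 5 | 2-(benzyloxy)-5-bromo-3-methoxyphenyl formate | COc1cc(Br)cc(OC=O)c1OCc1ccccc1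
F6 | step 5 | 2-(benzyloxy)-5-bromo-3-methoxyphenol | COc1cc(Br)cc(O)c1OCc1ccccc1
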